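**Assumption:** enolised di- and triketones (13, 14, 26, F2) are written as one tautomer and CIP labels refer to that tautomer; the label of the quaternary carbon changes from S (ketal series 4–13) to R (14, 26) only because substituent priorities change, not the geometry.

## Retrosynthetic overview

1. Target 26 ⇒ disconnect the methylene bridge: Michael addition of the enantiopure acyl-trione 14 to the o-quinone methide 25, released from the Mannich base 24.
2. 24 ⇒ 5-methoxyresorcinol by two directed ortho-metalations (aminomethylation between the two OMOM groups, then hexanoylation at one of the two equivalent remaining positions), so the arene regiochemistry is fixed by symmetry.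
3. 14 ⇒ ketal-protected 2-butanoyl-1,3-dione 13 ⇒ 1,3-dione 11 ⇒ enone 8 ⇒ ketone 6. The ketal keeps the two sides of the quaternary carbon different until the butanoyl group is in place.
4. 6 ⇒ (2S,3S)-hydroxy ketone 3, from yeast desymmetrisation of the prochiral dione 2 (this sets the quaternary centre); allyl becomes prenyl by cross-metathesis.
5. Ring order: both six-membered rings are bought (cyclohexanedione, resorcinol); the only ring formed is the temporary dioxolane (step 3, removed in step 10).

## Route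

**Step 1**
Reactants: 1 2-methylcyclohexane-1,3-dione
Product: 2 2-methyl-2-(prop-2-en-1-yl)cyclohexane-1,3-dione
Conditions: allyl bromide (1.5 equiv), 1 M aq. NaOH, rt, 24 h
Reagents that add atoms: allyl bromide, C=CCBr
Why: SN2 C-alkylation of the stabilised dione enolate in water, where hydrogen bonding to the enolate oxygens favours C- over O-allylation.

**Step 2**
Reactants: 2 2-methyl-2-(prop-2-en-1-yl)cyclohexane-1,3-dione
Product: 3 (2S,3S)-3-hydroxy-2-methyl-2-(prop-2-en-1-yl)cyclohexan-1-one
Conditions: baker's yeast (S. cerevisiae), sucrose, H2O, 30 °C, 48 h; chromatography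
Reagents that add atoms: none
Why: Enzymatic desymmetrising ketone reduction in which the yeast reductase reduces one of the two enantiotopic carbonyls from one face, setting the carbinol (3S) and the quaternary centre (2S) together (known for this substrate, >98% ee); the minor (2R,3S) diastereomer is removed by chromatography.

**Step 3**
Reactants: 3 (2S,3S)-3-hydroxy-2-methyl-2-(prop-2-en-1-yl)cyclohexan-1-one
Product: 4 (6S,7S)-6-methyl-6-(prop-2-en-1-yl)-1,4-dioxaspiro[4.5]decan-7-ol
Conditions: ethylene glycol (5 equiv), p-TsOH·H2O (5 mol %), benzene, reflux, Dean–Stark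
Reagents that add atoms: ethylene glycol, OCCO
Why: Acid-catalysed ketalisation masks the remaining ketone so the two carbons flanking the quaternary centre stay chemically distinct, and the terminal alkene and secondary alcohol are inert to it.

**Step 4**
Reactants: 4 (6S,7S)-6-methyl-6-(prop-2-en-1-yl)-1,4-dioxaspiro[4.5]decan-7-ol
Product: 5 (6S)-6-methyl-6-(prop-2-en-1-yl)-1,4-dioxaspiro[4.5]decan-7-one
Conditions: Dess–Martin periodinane (1.3 equiv), NaHCO3, CH2Cl2, 0 °C → rt
Reagents that add atoms: none
Why: Dess–Martin oxidation of the secondary alcohol under buffered conditions that leave the ketal alone; the quaternary centre has no α-hydrogen and cannot epimerise.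

**Step 5**
Reactants: 5 (6S)-6-methyl-6-(prop-2-en-1-yl)-1,4-dioxaspiro[4.5]decan-7-one
Product: 6 (6S)-6-methyl-6-(3-methylbut-2-en-1-yl)-1,4-dioxaspiro[4.5]decan-7-one
Conditions: Grubbs II (5 mol %), 2-methylbut-2-ene (excess), CH2Cl2, 40 °C, sealed tube
Reagents that add atoms: 2-methylbut-2-ene, CC=C(C)C
Why: Olefin cross-metathesis with a large excess of 2-methylbut-2-ene turns the terminal allyl group into prenyl, driven by loss of propene.

**Step 6**
Reactants: 6 (6S)-6-methyl-6-(3-methylbut-2-en-1-yl)-1,4-dioxaspiro[4.5]decan-7-one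
Product: 8 (6S)-6-methyl-6-(3-methylbut-2-en-1-yl)-1,4-dioxaspiro[4.5]dec-8-en-7-one, via trimethylsilyl enol ether 7 (not isolated)
Conditions: LDA, THF, −78 °C, then TMSCl; then Pd(OAc)2 (1.05 equiv), MeCN, rt
Reagents that add atoms: none
Why: Saegusa–Ito oxidation: C8 is the only enolisable position, so a single silyl enol ether forms and Pd(II) dehydrosilylates it to the enone while the trisubstituted prenyl alkene is untouched.

**Step 7**
Reactants: 8 (6S)-6-methyl-6-(3-methylbut-2-en-1-yl)-1,4-dioxaspiro[4.5]dec-8-en-7-one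
Product: 10 (6S)-9-hydroxy-6-methyl-6-(3-methylbut-2-en-1-yl)-1,4-dioxaspiro[4.5]decan-7-one (C9 epimers), via pinacol boronate 9 (not isolated)
Conditions: B2pin2 (1.1 equiv), CuCl (5 mol %), Xantphos (5 mol %), NaOt-Bu (10 mol %), MeOH (2 equiv), THF, rt; then NaBO3·4H2O, THF/H2O, rt
Reagents that add atoms: sodium perborate, [Na+].[Na+].O[B-]1(O)OO[B-](O)(O)OO1
Why: Copper-catalysed conjugate borylation puts boron on the enone β-carbon and perborate oxidises C–B to C–OH; the new C9 centre is irrelevant because it is oxidised in the next step.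

**Step 8**
Reactants: 10 (6S)-9-hydroxy-6-methyl-6-(3-methylbut-2-en-1-yl)-1,4-dioxaspiro[4.5]decan-7-one
Product: 11 (6S)-6-methyl-6-(3-methylbut-2-en-1-yl)-1,4-dioxaspiro[4.5]decane-7,9-dione
Conditions: Dess–Martin periodinane (1.2 equiv), NaHCO3, CH2Cl2, 0 °C → rt
Reagents that add atoms: none
Why: Dess–Martin oxidation of the β-hydroxy ketone gives the 1,3-diketone without acid, so the ketal cannot migrate or hydrolyse.

**Step 9**
Reactants: 11 (6S)-6-methyl-6-(3-methylbut-2-en-1-yl)-1,4-dioxaspiro[4.5]decane-7,9-dione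
Product: 13 (6S)-8-butanoyl-7-hydroxy-6-methyl-6-(3-methylbut-2-en-1-yl)-1,4-dioxaspiro[4.5]dec-7-en-9-one, via enol butanoate 12 (not isolated)
Conditions: butanoic acid (1.1 equiv), DCC (1.2 equiv), DMAP (1.0 equiv), CH2Cl2, rt, 24 h
Reagents that add atoms: butanoic acid, CCCC(=O)O
Why: Steglich O-acylation of the dione followed by DMAP-mediated O→C acyl migration (as in 2-acyldimedone syntheses) places butanoyl on C8, the only carbon between two carbonyls.

**Step 10**
Reactants: 13 (6S)-8-butanoyl-7-hydroxy-6-methyl-6-(3-methylbut-2-en-1-yl)-1,4-dioxaspiro[4.5]dec-7-en-9-one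
Product: 14 (4R)-2-butanoyl-3,5-dihydroxy-4-methyl-4-(3-methylbut-2-en-1-yl)cyclohexa-2,5-dien-1-one
Conditions: 1 M aq. HCl/THF (1:1), rt, 4 h
Reagents that add atoms: water, O
Why: Acid hydrolysis of the dioxolane unveils the third ring carbonyl only after the butanoyl group has differentiated the two sides, so no achiral trione is ever formed and the quaternary centre is carried over intact; prenylated β-triketones of the hop-acid type tolerate cold dilute mineral acid.

**Step 11**
Reactants: 15 5-methoxybenzene-1,3-diol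
Product: 16 1-methoxy-3,5-bis(methoxymethoxy)benzene
Conditions: MOMCl (2.5 equiv), i-Pr2NEt (3 equiv), CH2Cl2, 0 °C → rt
Reagents that add atoms: chloromethyl methyl ether, COCCl
Why: O-alkylation of both phenols gives MOM ethers that protect the phenols and later direct lithiation.

**Step 12**
Reactants: 16 1-methoxy-3,5-bis(methoxymethoxy)benzene
Product: 18 1-[4-methoxy-2,6-bis(methoxymethoxy)phenyl]-N,N-dimethylmethanamine, via aryllithium 17 (not isolated)
Conditions: n-BuLi (1.1 equiv), TMEDA, THF, 0 °C, 1 h; then Eschenmoser's salt (1.3 equiv), −78 °C → rt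
Reagents that add atoms: N,N-dimethylmethylideneammonium iodide, C=[N+](C)C.[I-]
Why: Directed ortho-metalation occurs at the carbon flanked by both OMOM groups (the strongest cooperative site), and Mannich-type trapping with the iminium salt installs the aminomethyl group at the future bridge terminus.

**Step 13**
Reactants: 19 hexanoyl chloride; 20 N,O-dimethylhydroxylamine hydrochloride
Product: 21 N-methoxy-N-methylhexanamide
Conditions: Et3N (2.2 equiv), CH2Cl2, 0 °C → rt
Reagents that add atoms: none
Why: Straightforward N-acylation of the hydroxylamine gives the Weinreb amide.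

**Step 14**
Reactants: 18 1-[4-methoxy-2,6-bis(methoxymethoxy)phenyl]-N,N-dimethylmethanamine; 21 N-methoxy-N-methylhexanamide
Product: 23 1-{3-[(dimethylamino)methyl]-6-methoxy-2,4-bis(methoxymethoxy)phenyl}hexan-1-one, via aryllithium 22 (not isolated)
Conditions: s-BuLi (1.2 equiv), TMEDA, THF, −78 °C, 1 h; then 21 (1.3 equiv), −78 → 0 °C; aq. NH4Cl
Reagents that add atoms: none
Why: The second directed ortho-metalation can only occur at the two equivalent ring C–H positions between OMOM and OMe, and the aryllithium adds once to the Weinreb amide (chelated tetrahedral intermediate) to give the ketone.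

**Step 15**
Reactants: 23 1-{3-[(dimethylamino)methyl]-6-methoxy-2,4-bis(methoxymethoxy)phenyl}hexan-1-one
Product: 24 1-{3-[(dimethylamino)methyl]-2,4-dihydroxy-6-methoxyphenyl}hexan-1-one hydrochloride
Conditions: 3 M HCl in MeOH, 40 °C, 3 h; evaporate, triturate with Et2O
Reagents that add atoms: hydrogen chloride, Cl
Why: Acid-catalysed cleavage of both MOM acetals, with the amine protonated so it cannot leave and trigger premature quinone methide formation.

**Step 16**
Reactants: 14 (4R)-2-butanoyl-3,5-dihydroxy-4-methyl-4-(3-methylbut-2-en-1-yl)cyclohexa-2,5-dien-1-one; 24 1-{3-[(dimethylamino)methyl]-2,4-dihydroxy-6-methoxyphenyl}hexan-1-one hydrochloride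
Product: 26 (4R)-2-butanoyl-6-[(3-hexanoyl-2,6-dihydroxy-4-methoxyphenyl)methyl]-3,5-dihydroxy-4-methyl-4-(3-methylbut-2-en-1-yl)cyclohexa-2,5-dien-1-one, via ortho-quinone methide 25 (not isolated)
Conditions: Et3N (3 equiv), 1,4-dioxane, 70 °C, N2; 24 added in portions to 14 (1.3 equiv)
Reagents that add atoms: none
Why: Mannich-base alkylation: the freed phenolic Mannich base loses dimethylamine to give the o-quinone methide, and Michael addition of the triketone enolate of 14 through C6 (its only C–H nucleophilic carbon) followed by rearomatisation forms the methylene bridge without touching the stereocentre.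

## Compound list

1 | 2-methylcyclohexane-1,3-dione | CC1C(=O)CCCC1=O | starting material
2 | 2-methyl-2-(prop-2-en-1-yl)cyclohexane-1,3-dione | C=CCC1(C)C(=O)CCCC1=O | intermediate
3 | (2S,3S)-3-hydroxy-2-methyl-2-(prop-2-en-1-yl)cyclohexan-1-one | O=C1CCC[C@H](O)[C@]1(C)CC=C | intermediate
4 | (6S,7S)-6-methyl-6-(prop-2-en-1-yl)-1,4-dioxaspiro[4.5]decan-7-ol | O1CCOC12CCC[C@H](O)[C@]2(C)CC=C | intermediate
5 | (6S)-6-methyl-6-(prop-2-en-1-yl)-1,4-dioxaspiro[4.5]decan-7-one | O1CCOC12CCCC(=O)[C@]2(C)CC=C | intermediate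
6 | (6S)-6-methyl-6-(3-methylbut-2-en-1-yl)-1,4-dioxaspiro[4.5]decan-7-one | O1CCOC12CCCC(=O)[C@]2(C)CC=C(C)C | intermediate
7 | trimethyl{[(6S)-6-methyl-6-(3-methylbut-2-en-1-yl)-1,4-dioxaspiro[4.5]dec-7-en-7-yl]oxy}silane | O1CCOC12CCC=C(O[Si](C)(C)C)[C@]2(C)CC=C(C)C | intermediate (not isolated)
8 | (6S)-6-methyl-6-(3-methylbut-2-en-1-yl)-1,4-dioxaspiro[4.5]dec-8-en-7-one | O1CCOC12CC=CC(=O)[C@]2(C)CC=C(C)C | intermediate
9 | (6S)-6-methyl-6-(3-methylbut-2-en-1-yl)-9-(4,4,5,5-tetramethyl-1,3,2-dioxaborolan-2-yl)-1,4-dioxaspiro[4.5]decan-7-one (C9 epimers) | O1CCOC12CC(B3OC(C)(C)C(C)(C)O3)CC(=O)[C@]2(C)CC=C(C)C | intermediate (not isolated)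
10 | (6S)-9-hydroxy-6-methyl-6-(3-methylbut-2-en-1-yl)-1,4-dioxaspiro[4.5]decan-7-one (C9 epimers) | O1CCOC12CC(O)CC(=O)[C@]2(C)CC=C(C)C | intermediate
11 | (6S)-6-methyl-6-(3-methylbut-2-en-1-yl)-1,4-dioxaspiro[4.5]decane-7,9-dione | O1CCOC12CC(=O)CC(=O)[C@]2(C)CC=C(C)C | intermediate
12 | (6S)-6-methyl-6-(3-methylbut-2-en-1-yl)-7-oxo-1,4-dioxaspiro[4.5]dec-8-en-9-yl butanoate | O1CCOC12CC(OC(=O)CCC)=CC(=O)[C@]2(C)CC=C(C)C | intermediate (not isolated)
13 | (6S)-8-butanoyl-7-hydroxy-6-methyl-6-(3-methylbut-2-en-1-yl)-1,4-dioxaspiro[4.5]dec-7-en-9-one | O1CCOC12CC(=O)C(C(=O)CCC)=C(O)[C@]2(C)CC=C(C)C | intermediate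
14 | (4R)-2-butanoyl-3,5-dihydroxy-4-methyl-4-(3-methylbut-2-en-1-yl)cyclohexa-2,5-dien-1-one | O=C1C=C(O)[C@@](C)(CC=C(C)C)C(O)=C1C(=O)CCC | intermediate
15 | 5-methoxybenzene-1,3-diol | COc1cc(O)cc(O)c1 | starting material
16 | 1-methoxy-3,5-bis(methoxymethoxy)benzene | COCOc1cc(OC)cc(OCOC)c1 | intermediate
17 | [4-methoxy-2,6-bis(methoxymethoxy)phenyl]lithium | [Li]c1c(OCOC)cc(OC)cc1OCOC | intermediate (not isolated)
18 | 1-[4-methoxy-2,6-bis(methoxymethoxy)phenyl]-N,N-dimethylmethanamine | CN(C)Cc1c(OCOC)cc(OC)cc1OCOC | intermediate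
19 | hexanoyl chloride | CCCCCC(=O)Cl | starting material
20 | N,O-dimethylhydroxylamine hydrochloride | Cl.CNOC | starting material
21 | N-methoxy-N-methylhexanamide | CCCCCC(=O)N(C)OC | intermediate
22 | {3-[(dimethylamino)methyl]-6-methoxy-2,4-bis(methoxymethoxy)phenyl}lithium | [Li]c1c(OC)cc(OCOC)c(CN(C)C)c1OCOC | intermediate (not isolated)
23 | 1-{3-[(dimethylamino)methyl]-6-methoxy-2,4-bis(methoxymethoxy)phenyl}hexan-1-one | CCCCCC(=O)c1c(OC)cc(OCOC)c(CN(C)C)c1OCOC | intermediate
24 | 1-{3-[(dimethylamino)methyl]-2,4-dihydroxy-6-methoxyphenyl}hexan-1-one hydrochloride | CCCCCC(=O)c1c(OC)cc(O)c(C[NH+](C)C)c1O.[Cl-] | intermediate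
25 | 2-hexanoyl-5-hydroxy-3-methoxy-6-methylidenecyclohexa-2,4-dien-1-one | CCCCCC(=O)C1=C(OC)C=C(O)C(=C)C1=O | intermediate (not isolated)
26 | (4R)-2-butanoyl-6-[(3-hexanoyl-2,6-dihydroxy-4-methoxyphenyl)methyl]-3,5-dihydroxy-4-methyl-4-(3-methylbut-2-en-1-yl)cyclohexa-2,5-dien-1-one | CCCCCC(=O)c1c(OC)cc(O)c(CC2=C(O)[C@@](C)(CC=C(C)C)C(O)=C(C(=O)CCC)C2=O)c1O | target

## Totals and fallbacks

Total step count: 16. Longest linear sequence: 11 steps (steps 1–10, then step 16); the arene branch is steps 11, 12, 14, 15, with step 13 as a one-step side branch.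

Steps most likely to fail:

**Step 16 (quinone-methide Michael coupling).** Risks are oligomerisation of 25, attack of 25 on the free ring C–H of a second aryl unit, and base-induced exchange of the methylene bridge. The fallback replaces the quinone methide by an enolate C-benzylation with a fully protected benzylic halide. It sets out from 23 (with 14). Ethyl chloroformate (toluene, 0 °C → rt) cleaves the benzylic C–N bond of 23 to give 1-[3-(chloromethyl)-6-methoxy-2,4-bis(methoxymethoxy)phenyl]hexan-1-one F1. The caesium enolate of 14 (Cs2CO3, DMF, 0 °C) is C-alkylated at C6 by F1 to give (4R)-2-butanoyl-6-{[3-hexanoyl-4-methoxy-2,6-bis(methoxymethoxy)phenyl]methyl}-3,5-dihydroxy-4-methyl-4-(3-methylbut-2-en-1-yl)cyclohexa-2,5-dien-1-one F2. HCl in MeOH at rt then removes both MOM groups and the route is rejoined at 26.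

**Step 14 (second lithiation and acylation).** The hindered, chelated aryllithium 22 may deprotonate the Weinreb amide 21 instead of adding to it. The fallback swaps acyl substitution for carbonyl addition followed by oxidation. It sets out from 18: 22 is generated in the same way and quenched with hexanal at −78 °C to give 1-{3-[(dimethylamino)methyl]-6-methoxy-2,4-bis(methoxymethoxy)phenyl}hexan-1-ol F3 (racemic carbinol). Swern oxidation of F3 comes back to the route at 23.

**Step 12 (first lithiation and aminomethylation).** Risks are the lithiation site and the heterogeneous quench with the sparingly soluble iminium salt. The fallback builds the benzylic amine by formylation and reductive amination. It sets out from 16: 17 is quenched with DMF to give 4-methoxy-2,6-bis(methoxymethoxy)benzaldehyde F4, whose symmetry can be checked by NMR. Reductive amination of F4 (Me2NH·HCl, Et3N, NaBH(OAc)3, 1,2-dichloroethane, rt) comes back to the route at 18.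

## Further compounds

F1 | step 16 | 1-[3-(chloromethyl)-6-methoxy-2,4-bis(methoxymethoxy)phenyl]hexan-1-one | CCCCCC(=O)c1c(OC)cc(OCOC)c(CCl)c1OCOC
F2 | step 16 | (4R)-2-butanoyl-6-{[3-hexanoyl-4-methoxy-2,6-bis(methoxymethoxy)phenyl]methyl}-3,5-dihydroxy-4-methyl-4-(3-methylbut-2-en-1-yl)cyclohexa-2,5-dien-1-one | CCCCCC(=O)c1c(OC)cc(OCOC)c(CC2=C(O)[C@@](C)(CC=C(C)C)C(O)=C(C(=O)CCC)C2=O)c1OCOC
F3 | step 14 | 1-{3-[(dimethylamino)methyl]-6-methoxy-2,4-bis(methoxymethoxy)phenyl}hexan-1-ol | CCCCCC(O)c1c(OC)cc(OCOC)c(CN(C)C)c1OCOC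
F4 | step 12 | 4-methoxy-2,6-bis(methoxymethoxy)benzaldehyde | COCOc1cc(OC)cc(OCOC)c1C=O
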